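The route rests on disconnecting the lactone C16–O–C12 bond. The tertiary lactone oxygen on C12 beside the free secondary C11 hydroxyl, inside the seven-membered ring O–C12–C13–C14–C1–C15–C16 that bridges the 14-membered carbocycle, is read as an 11,12-epoxide opened by the C16 acid. In one operation the transannular, acid-promoted lactonisation closes that ring, forms the O–C12 bond with inversion and frees the C11 alcohol. Its precursor is the macrocyclic (3Z,7Z)-diene acid 27 carrying the cis-(11R,12S)-epoxide and a C6 silyl ether. It is assembled from (S)-limonene (C1), a three-component allylboration (C6, 3Z), Sharpless epoxidation and a ring-closing Suzuki coupling. C3=C4 is epoxidised last.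

Key step: step 21

Remark: cembrane numbering is used for all compounds, open-chain ones included (ring C1–C14; C15 carries methylene C17 and carbonyl carbon C16; C18, C19, C20 are the methyls on C4, C8, C12).

Step 1
Reactants: 1 (S)-limonene
Product: 3 (5S)-7-hydroxy-5-(prop-1-en-2-yl)heptan-2-one, via keto aldehyde 2 (not isolated)
Conditions: O3 (1 equiv), CH2Cl2/MeOH, −78 °C; Me2S, −78 °C to rt; NaBH(OAc)3, AcOH, 0 °C to rt
Reagents that add atoms: ozone [O-][O+]=O
Why: Criegee ozonolysis attacks the electron-richer trisubstituted ring alkene in preference to the isopropenyl group, and NaBH(OAc)3 then reduces only the aldehyde of 2 (chemoselective hydride reduction); C1 keeps the S configuration of limonene.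

Step 2
Reactants: 3 (5S)-7-hydroxy-5-(prop-1-en-2-yl)heptan-2-one
Product: 4 (3S)-6-oxo-3-(prop-1-en-2-yl)heptyl N,N-diisopropylcarbamate
Conditions: i-Pr2NCOCl, Et3N, CH2Cl2, reflux
Reagents that add atoms: N,N-diisopropylcarbamoyl chloride CC(C)N(C(C)C)C(Cl)=O
Why: Carbamoylation of the primary alcohol (Hoppe carbamate synthesis) tolerates the methyl ketone and provides the directing and leaving group needed in step 8.

Step 3
Reactants: 4 (3S)-6-oxo-3-(prop-1-en-2-yl)heptyl N,N-diisopropylcarbamate
Product: 5 (3S)-3-(3-hydroxyprop-1-en-2-yl)-6-oxoheptyl N,N-diisopropylcarbamate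
Conditions: SeO2 (cat.), t-BuOOH, salicylic acid (cat.), CH2Cl2, rt
Reagents that add atoms: tert-butyl hydroperoxide CC(C)(C)OO
Why: Sharpless SeO2/t-BuOOH allylic oxidation (ene reaction, then [2,3]-sigmatropic shift) hydroxylates methyl C16 of the only alkene present; it is placed here because the later trisubstituted alkenes would be oxidised faster.

Step 4
Reactants: 5 (3S)-3-(3-hydroxyprop-1-en-2-yl)-6-oxoheptyl N,N-diisopropylcarbamate
Product: 6 (3S)-3-[3-(tert-butyldimethylsilyloxy)prop-1-en-2-yl]-6-oxoheptyl N,N-diisopropylcarbamate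
Conditions: t-BuMe2SiCl, imidazole, DMF, 0 °C to rt
Reagents that add atoms: tert-butyldimethylsilyl chloride CC(C)(C)[Si](C)(C)Cl
Why: Imidazole-mediated silylation protects the primary allylic C16 alcohol through the organometallic steps.

Step 5
Reactants: 6 (3S)-3-[3-(tert-butyldimethylsilyloxy)prop-1-en-2-yl]-6-oxoheptyl N,N-diisopropylcarbamate
Product: 8 (3S)-3-[3-(tert-butyldimethylsilyloxy)prop-1-en-2-yl]-7-(trimethylsilyl)hept-6-ynyl N,N-diisopropylcarbamate, via enol phosphate 7 (not isolated)
Conditions: LiN(i-Pr)2, THF, −78 °C; ClP(O)(OEt)2; LiN(i-Pr)2 (2.3 equiv), −78 °C to rt; Me3SiCl, −78 °C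
Reagents that add atoms: chlorotrimethylsilane C[Si](C)(C)Cl
Why: Negishi alkyne synthesis: kinetic deprotonation on the methyl side gives enol phosphate 7, elimination gives the lithium acetylide, and C-silylation masks the ketone as a base-stable alkyne whose former methyl carbon is now C11.

Step 6
Reactants: 9 but-2-yn-1-ol
Product: 10 (Z)-3-iodobut-2-en-1-ol
Conditions: NaAlH2(OCH2CH2OMe)2, Et2O, 0 °C to rt; I2, −78 °C
Reagents that add atoms: iodine II
Why: Hydroxyl-directed trans-hydroalumination of the propargylic alcohol places aluminium on the distal alkyne carbon cis to the carbinol carbon, and iodinolysis with retention gives the Z vinyl iodide (C19, C8, C7, C6).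

Step 7
Reactants: 10 (Z)-3-iodobut-2-en-1-ol
Product: 11 (Z)-3-iodobut-2-enal
Conditions: MnO2, CH2Cl2, rt; used at once
Reagents that add atoms: none
Why: MnO2 oxidation of the allylic alcohol is neutral and should leave the Z geometry intact when the aldehyde is used immediately.

Step 8
Reactants: 8 (3S)-3-[3-(tert-butyldimethylsilyloxy)prop-1-en-2-yl]-7-(trimethylsilyl)hept-6-ynyl N,N-diisopropylcarbamate; 12 2-isopropenyl-4,4,5,5-tetramethyl-1,3,2-dioxaborolane; 11 (Z)-3-iodobut-2-enal
Product: 14 (1S,6R,3Z,7Z)-C6 alcohol C8 vinyl iodide, via allylic pinacol boronate 13 (not isolated)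
Conditions: s-BuLi, (−)-sparteine, Et2O, −78 °C; 12, −78 °C; MgBr2·OEt2, reflux; 11, −78 °C to rt
Reagents that add atoms: none
Why: Hoppe–Aggarwal lithiation–borylation–allylboration: (−)-sparteine-directed removal of the pro-S proton at C3, borylation with retention and 1,2-metallate shift with inversion should give the (3R)-allylboronate 13, which adds to 11 through a chair transition state with the C2 chain axial (avoiding A(1,2) strain with methyl C18) and the iodoalkenyl group equatorial, setting the 3Z alkene, the C5–C6 bond and the 6R carbinol.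

Step 9
Reactants: 14 (1S,6R,3Z,7Z)-C6 alcohol C8 vinyl iodide
Product: 15 (1S,6R,3Z,7Z)-bis-TBS ether silylalkyne
Conditions: t-BuMe2SiOTf, 2,6-lutidine, CH2Cl2, −78 °C
Reagents that add atoms: tert-butyldimethylsilyl triflate CC(C)(C)[Si](C)(C)OS(=O)(=O)C(F)(F)F
Why: Silyl triflate silylation of the hindered secondary allylic alcohol installs the C6 TBS ether that is carried to the end.

Step 10
Reactants: 15 (1S,6R,3Z,7Z)-bis-TBS ether silylalkyne
Product: 16 (1S,6R,3Z,7Z)-terminal alkyne
Conditions: K2CO3, MeOH, rt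
Reagents that add atoms: none
Why: Base-catalysed methanolysis cleaves only the alkynyl C–Si bond (protodesilylation); silyl ethers and vinyl iodide are inert.

Step 11
Reactants: 16 (1S,6R,3Z,7Z)-terminal alkyne
Product: 17 (1S,6R,3Z,7Z)-methyl ynoate
Conditions: EtMgBr, THF, 0 °C to rt; ClCO2Me, −40 °C to 0 °C
Reagents that add atoms: methyl chloroformate COC(Cl)=O
Why: EtMgBr metallates the terminal alkyne without exchanging the vinyl iodide, and acylation of the acetylide with the chloroformate adds C10.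

Step 12
Reactants: 17 (1S,6R,3Z,7Z)-methyl ynoate
Product: 18 (1S,6R,3Z,7Z,11Z)-methyl enoate
Conditions: Me2CuLi (from CuI and MeLi), THF, −78 °C; MeOH quench at −78 °C
Reagents that add atoms: lithium dimethylcuprate [Li+].C[Cu-]C
Why: syn-Carbocupration of the 2-ynoate at −78 °C and low-temperature protonation with retention (Corey–Katzenellenbogen conjugate addition) should give the 11Z enoate with C13 cis to C10 and installs methyl C20.

Step 13
Reactants: 18 (1S,6R,3Z,7Z,11Z)-methyl enoate
Product: 19 (1S,6R,3Z,7Z,11Z)-C10 allylic alcohol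
Conditions: i-Bu2AlH, CH2Cl2, −78 °C
Reagents that add atoms: none
Why: DIBAL 1,2-reduction of the enoate gives the Z allylic alcohol and leaves silyl ethers and vinyl iodide untouched.

Step 14
Reactants: 19 (1S,6R,3Z,7Z,11Z)-C10 allylic alcohol
Product: 20 (1S,6R,11R,12S,3Z,7Z)-cis-epoxy alcohol
Conditions: Ti(OiPr)4, D-(−)-diethyl tartrate, t-BuOOH, 4 Å MS, CH2Cl2, −20 °C
Reagents that add atoms: tert-butyl hydroperoxide CC(C)(C)OO
Why: Katsuki–Sharpless asymmetric epoxidation acts only on the free allylic alcohol and, with D-(−)-tartrate (the mirror-image series to epoxynerol from L-(+)-tartrate), should give the cis (11R,12S) epoxide under reagent control.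

Step 15
Reactants: 20 (1S,6R,11R,12S,3Z,7Z)-cis-epoxy alcohol
Product: 21 (1S,6R,3Z,7Z)-cis-epoxy C10 bromide
Conditions: CBr4, PPh3, 2,6-lutidine, CH2Cl2, 0 °C
Reagents that add atoms: carbon tetrabromide BrC(Br)(Br)Br
Why: Buffered Appel bromination converts the primary epoxy alcohol into an SN2-active bromide without opening the trisubstituted epoxide (same spatial arrangement; the C11 descriptor becomes S only because bromine changes the priorities).

Step 16
Reactants: 21 (1S,6R,3Z,7Z)-cis-epoxy C10 bromide; 22 bis(pinacolatoboryl)methane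
Product: 23 (1S,6R,11R,12S,3Z,7Z)-C9 pinacol boronate
Conditions: NaOt-Bu, THF, rt
Reagents that add atoms: none
Why: Morken deborylative alkylation: the alkoxide removes one boryl group of 22 to give an α-boryl carbanion that displaces the primary bromide (SN2), adding C9 as a CH2–Bpin handle.

Step 17
Reactants: 23 (1S,6R,11R,12S,3Z,7Z)-C9 pinacol boronate
Product: 24 (1S,6R,11R,12S,3Z,7Z)-macrocyclic bis-TBS ether epoxide
Conditions: Pd(OAc)2, RuPhos, KOH, THF/H2O, 70 °C, slow addition to high dilution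
Reagents that add atoms: none
Why: Intramolecular sp3–sp2 Suzuki–Miyaura coupling forms the C8–C9 bond with retention of the vinyl iodide geometry (7Z) and closes the 14-membered ring; the base-stable epoxide and silyl ethers should survive.

Step 18
Reactants: 24 (1S,6R,11R,12S,3Z,7Z)-macrocyclic bis-TBS ether epoxide
Product: 25 (1S,6R,11R,12S,3Z,7Z)-macrocyclic C16 allylic alcohol
Conditions: NH4F, MeOH, 50 °C
Reagents that add atoms: none
Why: Fluoride-mediated selective desilylation removes the unhindered primary allylic TBS ether much faster than the hindered secondary one at C6.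

Step 19
Reactants: 25 (1S,6R,11R,12S,3Z,7Z)-macrocyclic C16 allylic alcohol
Product: 26 (1S,6R,11R,12S,3Z,7Z)-macrocyclic C16 enal
Conditions: MnO2, CH2Cl2, rt
Reagents that add atoms: none
Why: MnO2 oxidises only the allylic alcohol, giving the 2-substituted acrolein.

Step 20
Reactants: 26 (1S,6R,11R,12S,3Z,7Z)-macrocyclic C16 enal
Product: 27 (1S,6R,11R,12S,3Z,7Z)-macrocyclic epoxy acid
Conditions: NaClO2, NaH2PO4, 2-methyl-2-butene, t-BuOH/H2O, 0 °C; cold work-up at pH 5
Reagents that add atoms: sodium chlorite [Na+].[O-]Cl=O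
Why: Pinnick–Lindgren chlorite oxidation with an alkene scavenger converts the enal into the acrylic acid without touching the trisubstituted alkenes, and the cold buffered work-up is meant to keep the epoxy acid intact.

Step 21
Reactants: 27 (1S,6R,11R,12S,3Z,7Z)-macrocyclic epoxy acid
Product: 28 (1S,6R,11R,12R,3Z,7Z)-bridged hydroxy lactone C6 TBS ether
Conditions: CSA (0.1 equiv), CH2Cl2, 0 °C to rt
Reagents that add atoms: none
Why: CSA protonates the 11,12-epoxide and the C16 carboxyl oxygen, held over C12 by its attachment at C1, attacks the tertiary carbon from the face opposite the C12–O bond in a loose SN2 opening, so the O–C12 bond forms with inversion and the epoxide oxygen stays on C11 as the free alcohol. The closest known reaction type is the acid-promoted cyclisation of epoxy carboxylic acids to hydroxy lactones by attack at the more substituted epoxide carbon, here run across the ring. The seven-membered lactone (O–C12–C13–C14–C1–C15–C16) closes in 7-exo-tet mode with respect to the breaking C12–O bond, whereas attack at C11 would be an 8-endo closure at a less cation-stabilising secondary carbon. The new C12 stereocentre (R) is fixed by stereospecific inversion of the (12S) epoxide carbon installed in step 14, and C11 keeps its configuration. The step needs O-attack at C12 to beat transannular participation of the C3=C4 and C7=C8 π bonds and loss of the C6 silyl ether; a weak sulfonic acid in a non-ionising solvent at low temperature and the proximity of the carboxyl group should secure this, and C3=C4 is left unepoxidised until afterwards so that no second epoxide competes for the acid.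

Step 22
Reactants: 28 (1S,6R,11R,12R,3Z,7Z)-bridged hydroxy lactone C6 TBS ether
Product: 29 (1S,3R,4S,6R,11R,12R,7Z)-3,4-epoxy lactone C6 TBS ether
Conditions: mCPBA, NaHCO3, CH2Cl2, −20 °C to 0 °C
Reagents that add atoms: 3-chloroperbenzoic acid OOC(=O)c1cccc(Cl)c1
Why: Prilezhaev epoxidation: C3=C4 is the only electron-rich, unhindered alkene (C7=C8 is inductively deactivated and shielded by the allylic OTBS, C15=C17 is conjugated to the lactone), and peripheral attack on the bridged macrocycle is expected to give the (3R,4S) epoxide.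

Step 23
Reactants: 29 (1S,3R,4S,6R,11R,12R,7Z)-3,4-epoxy lactone C6 TBS ether
Product: 30 CNP0250657.1
Conditions: Bu4NF, AcOH, THF, 0 °C to rt
Reagents that add atoms: none
Why: Acetic acid-buffered fluoride desilylation should free the C6 alcohol without harming the two epoxides or the α-methylene lactone.

Compound list
1 | (S)-limonene | CC1=CC[C@H](CC1)C(C)=C | starting material
2 | (3S)-6-oxo-3-(prop-1-en-2-yl)heptanal (keto aldehyde; C3 aldehyde; C12 ketone) | C=C(C)[C@H](CC=O)CCC(C)=O | intermediate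
3 | (5S)-7-hydroxy-5-(prop-1-en-2-yl)heptan-2-one | C=C(C)[C@H](CCO)CCC(C)=O | intermediate
4 | (3S)-6-oxo-3-(prop-1-en-2-yl)heptyl N,N-diisopropylcarbamate | C=C(C)[C@H](CCOC(=O)N(C(C)C)C(C)C)CCC(C)=O | intermediate
5 | (3S)-3-(3-hydroxyprop-1-en-2-yl)-6-oxoheptyl N,N-diisopropylcarbamate | C=C(CO)[C@H](CCOC(=O)N(C(C)C)C(C)C)CCC(C)=O | intermediate
6 | (3S)-3-[3-(tert-butyldimethylsilyloxy)prop-1-en-2-yl]-6-oxoheptyl N,N-diisopropylcarbamate | C=C(CO[Si](C)(C)C(C)(C)C)[C@H](CCOC(=O)N(C(C)C)C(C)C)CCC(C)=O | intermediate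
7 | enol phosphate: (3S)-6-(diethoxyphosphoryloxy)-3-[3-(tert-butyldimethylsilyloxy)prop-1-en-2-yl]hept-6-enyl N,N-diisopropylcarbamate | C=C(CO[Si](C)(C)C(C)(C)C)[C@H](CCOC(=O)N(C(C)C)C(C)C)CCC(=C)OP(=O)(OCC)OCC | intermediate
8 | (3S)-3-[3-(tert-butyldimethylsilyloxy)prop-1-en-2-yl]-7-(trimethylsilyl)hept-6-ynyl N,N-diisopropylcarbamate | C=C(CO[Si](C)(C)C(C)(C)C)[C@H](CCOC(=O)N(C(C)C)C(C)C)CCC#C[Si](C)(C)C | intermediate
9 | but-2-yn-1-ol | CC#CCO | starting material
10 | (Z)-3-iodobut-2-en-1-ol | OC/C=C(/C)I | intermediate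
11 | (Z)-3-iodobut-2-enal | O=C/C=C(/C)I | intermediate
12 | 2-isopropenyl-4,4,5,5-tetramethyl-1,3,2-dioxaborolane | CC(=C)B1OC(C)(C)C(C)(C)O1 | starting material
13 | allylic pinacol boronate (1S,3R): C3 carries Bpin and the C4 isopropenyl group; C16 OTBS; C12≡C11–SiMe3 | C=C(C)[C@H](B1OC(C)(C)C(C)(C)O1)C[C@H](CCC#C[Si](C)(C)C)C(=C)CO[Si](C)(C)C(C)(C)C | intermediate
14 | (1S,6R,3Z,7Z)-C6 alcohol C8 vinyl iodide: C1 carries C15(=C17)–C16H2OTBS; chain C2–C3=C4(C18)–C5–C6(OH)–C7=C8(I)–C19; chain C14–C13–C12≡C11–SiMe3 | CC(C)(C)[Si](C)(C)OCC(=C)[C@H](C/C=C(/C)C[C@@H](O)/C=C(/C)I)CCC#C[Si](C)(C)C | intermediate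
15 | (1S,6R,3Z,7Z)-bis-TBS ether silylalkyne (14 with C6 OTBS) | CC(C)(C)[Si](C)(C)OCC(=C)[C@H](C/C=C(/C)C[C@@H](O[Si](C)(C)C(C)(C)C)/C=C(/C)I)CCC#C[Si](C)(C)C | intermediate
16 | (1S,6R,3Z,7Z)-terminal alkyne (C12≡C11–H) | CC(C)(C)[Si](C)(C)OCC(=C)[C@H](C/C=C(/C)C[C@@H](O[Si](C)(C)C(C)(C)C)/C=C(/C)I)CCC#C | intermediate
17 | (1S,6R,3Z,7Z)-methyl ynoate (C12≡C11–C10O2Me) | CC(C)(C)[Si](C)(C)OCC(=C)[C@H](C/C=C(/C)C[C@@H](O[Si](C)(C)C(C)(C)C)/C=C(/C)I)CCC#CC(=O)OC | intermediate
18 | (1S,6R,3Z,7Z,11Z)-methyl enoate (C12(C20)=C11–C10O2Me; C13 cis to C10) | CC(C)(C)[Si](C)(C)OCC(=C)[C@H](C/C=C(/C)C[C@@H](O[Si](C)(C)C(C)(C)C)/C=C(/C)I)CC/C(C)=C\C(=O)OC | intermediate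
19 | (1S,6R,3Z,7Z,11Z)-C10 allylic alcohol | CC(C)(C)[Si](C)(C)OCC(=C)[C@H](C/C=C(/C)C[C@@H](O[Si](C)(C)C(C)(C)C)/C=C(/C)I)CC/C(C)=C\CO | intermediate
20 | (1S,6R,11R,12S,3Z,7Z)-cis-epoxy alcohol (C10 OH) | CC(C)(C)[Si](C)(C)OCC(=C)[C@H](C/C=C(/C)C[C@@H](O[Si](C)(C)C(C)(C)C)/C=C(/C)I)CC[C@]1(C)O[C@@H]1CO | intermediate
21 | (1S,6R,3Z,7Z)-cis-epoxy C10 bromide (epoxide as in 20; descriptors 11S,12S by priority change) | CC(C)(C)[Si](C)(C)OCC(=C)[C@H](C/C=C(/C)C[C@@H](O[Si](C)(C)C(C)(C)C)/C=C(/C)I)CC[C@]1(C)O[C@@H]1CBr | intermediate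
22 | bis(pinacolatoboryl)methane | CC1(C)OB(CB2OC(C)(C)C(C)(C)O2)OC1(C)C | starting material
23 | (1S,6R,11R,12S,3Z,7Z)-C9 pinacol boronate (C10–C9H2–Bpin) | CC(C)(C)[Si](C)(C)OCC(=C)[C@H](C/C=C(/C)C[C@@H](O[Si](C)(C)C(C)(C)C)/C=C(/C)I)CC[C@]1(C)O[C@@H]1CCB2OC(C)(C)C(C)(C)O2 | intermediate
24 | (1S,6R,11R,12S,3Z,7Z)-macrocyclic bis-TBS ether epoxide (C16 OTBS; C6 OTBS) | C=C(CO[Si](C)(C)C(C)(C)C)[C@@H]1C/C=C(/C)C[C@@H](O[Si](C)(C)C(C)(C)C)/C=C(/C)CC[C@H]2O[C@@]2(C)CC1 | intermediate
25 | (1S,6R,11R,12S,3Z,7Z)-macrocyclic C16 allylic alcohol | C=C(CO)[C@@H]1C/C=C(/C)C[C@@H](O[Si](C)(C)C(C)(C)C)/C=C(/C)CC[C@H]2O[C@@]2(C)CC1 | intermediate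
26 | (1S,6R,11R,12S,3Z,7Z)-macrocyclic C16 enal | C=C(C=O)[C@@H]1C/C=C(/C)C[C@@H](O[Si](C)(C)C(C)(C)C)/C=C(/C)CC[C@H]2O[C@@]2(C)CC1 | intermediate
27 | (1S,6R,11R,12S,3Z,7Z)-macrocyclic epoxy acid (key-step precursor) | C=C(C(=O)O)[C@@H]1C/C=C(/C)C[C@@H](O[Si](C)(C)C(C)(C)C)/C=C(/C)CC[C@H]2O[C@@]2(C)CC1 | intermediate
28 | (1S,6R,11R,12R,3Z,7Z)-bridged hydroxy lactone C6 TBS ether (key-step product) | C=C1C(=O)O[C@]2(C)CC[C@H]1C/C=C(/C)C[C@@H](O[Si](C)(C)C(C)(C)C)/C=C(/C)CC[C@H]2O | intermediate
29 | (1S,3R,4S,6R,11R,12R,7Z)-3,4-epoxy lactone C6 TBS ether | C=C1C(=O)O[C@]2(C)CC[C@H]1C[C@H]1O[C@@]1(C)C[C@@H](O[Si](C)(C)C(C)(C)C)/C=C(/C)CC[C@H]2O | intermediate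
30 | CNP0250657.1 (1S,3R,4S,6R,11R,12R,7Z) | C=C1C(=O)O[C@]2(C)CC[C@H]1C[C@H]1O[C@@]1(C)C[C@@H](O)/C=C(/C)CC[C@H]2O | target

Total step count: 23. Longest linear sequence: 21 steps (steps 1–5 and 8–23, from (S)-limonene); steps 6 and 7 make aldehyde 11 from but-2-yn-1-ol.

Steps most likely to fail

Step 17 (ring closure). What may go wrong: boron-to-palladium transfer of the primary alkyl pinacol boronate is slow at high dilution, so protodeboronation, β-hydride elimination or intermolecular coupling outrun macrocyclisation. The fallback sets out from 23 and comes back at 24, replacing the boron nucleophile by an organozinc one. The C–B bond of 23 is oxidised with NaBO3 in THF/H2O to the primary C9 alcohol F1. This is converted with I2, PPh3 and imidazole into the primary C9 iodide F2. Zinc is inserted (Zn dust, LiCl, THF, 25 °C, conditions under which the alkenyl iodide should stay untouched) to give the alkylzinc iodide F3. The ring is then closed by intramolecular Negishi coupling (Pd2(dba)3, SPhos, THF, high dilution), which needs neither base nor water.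

Step 8 (three-component assembly). What may go wrong: incomplete stereocontrol at C6, through partial loss of configuration of the lithiated carbamate before borylation or a competing non-chair allylboration, so that 14 is formed together with its C6 epimer. The fallback sets out from 14 (as the epimer mixture) and comes back at 14, replacing chirality transfer by reagent control. The mixture is oxidised with Dess–Martin periodinane (NaHCO3, CH2Cl2, 0 °C) to the single C6 ketone F4, a β-iodo enone. Corey–Bakshi–Shibata reduction with (S)-2-methyl-CBS-oxazaborolidine and catecholborane at −78 °C should then return the 6R alcohol.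

Step 22 (last epoxidation). What may go wrong: poor facial selectivity of peracid delivery to C3=C4, which only the substrate controls, or partial attack at C7=C8. The fallback sets out from 28 and comes back at 29, replacing substrate control by catalyst control. It uses the dioxirane generated from Shi's fructose-derived ketone, or its enantiomer, whichever is matched, with KHSO5 (Oxone) in buffered MeCN/dimethoxymethane/H2O at 0 °C. No new compound arises (F0).

Further compounds
F1 | step 17 | (1S,6R,11R,12S,3Z,7Z)-C9 primary alcohol (23 with CH2OH in place of CH2Bpin) | CC(C)(C)[Si](C)(C)OCC(=C)[C@H](C/C=C(/C)C[C@@H](O[Si](C)(C)C(C)(C)C)/C=C(/C)I)CC[C@]1(C)O[C@@H]1CCO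
F2 | step 17 | (1S,6R,11R,12S,3Z,7Z)-C9 primary iodide | CC(C)(C)[Si](C)(C)OCC(=C)[C@H](C/C=C(/C)C[C@@H](O[Si](C)(C)C(C)(C)C)/C=C(/C)I)CC[C@]1(C)O[C@@H]1CCI
F3 | step 17 | (1S,6R,11R,12S,3Z,7Z)-C9 alkylzinc iodide | CC(C)(C)[Si](C)(C)OCC(=C)[C@H](C/C=C(/C)C[C@@H](O[Si](C)(C)C(C)(C)C)/C=C(/C)I)CC[C@]1(C)O[C@@H]1CC[Zn]I
F4 | step 8 | (1S,3Z,7Z)-C6 ketone (β-iodo enone from 14) | CC(C)(C)[Si](C)(C)OCC(=C)[C@H](C/C=C(/C)CC(=O)/C=C(/C)I)CCC#C[Si](C)(C)C
F0 | step 22 | none | none
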